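1. Book the starting material of each flask as fractions of its charge, and ask where it stands at 2.5 h.

| flask | starting material | second substrate | free catalyst | remark | time |
|---|---|---|---|---|---|
| noon | 1 M | 1.5 M | 2.6 mM | run made earlier |  |
| Thursday's | 1.5 M | 1.50 M | 2.0 mM |  | 2.5 h |
| Friday's | 1.5 M | 1.50 M | 1.2 mM |  | 2.5 h |
| Saturday's | 1.5 M | 1.50 M | 5.0 mM |  | 2.5 h |
| Tuesday's | 1.5 M | 1.50 M | 2.6 mM |  | 2.5 h |
| Monday's | 1.5 M | 1.50 M | 0.80 mM |  | 2.5 h |
| Sunday's | 1.5 M | 1.50 M | 4.0 mM |  | 2.5 h |

noon run (percent of the starting material charged): time / min: target / % = 3.00: 0.8; 8.00: 5.5; 15.0: 7.3; 25.0: 11.7; 30.0: 15.7; 40.0: 17.6; 50.0: 19.6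

(readings scatter by 1 percentage point)

- percent here means starting material units held: one spent catalyst counts as two
- on the list of suspects stand: catalyst intermediate A -> free catalyst + target; catalyst intermediate B -> free catalyst + second product; target -> over-reaction product; second substrate + free catalyst <-> catalyst intermediate B; 2 second substrate -> self-condensation product; catalyst intermediate A + target -> spent catalyst; starting material + free catalyst <-> catalyst intermediate A
- no earlier run changes the charge of free catalyst; that part of a forecast is a guess

- all flasks from highest to lowest amount of target, in percent of the starting material charged, at 2.5 h (Thursday's / Friday's / Saturday's / Tuesday's / Monday's / Sunday's)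
- the amount of target, in percent of the starting material charged of the flask you put first, at 2.5 h
- the amount of target, in percent of the starting material charged of the flask you put last, at 2.5 h

2. We first read a pace from the noon run. At 30.0 min it holds 15.7 % of target, which gives a turnover frequency of 2.01 /min per catalyst. This is a reading and carries the scatter of 1 percentage point. The later climb is slower, so we are taking an early pace.

3. If a catalyst kept that pace, it would make 302 turns in 2.5 h. In powers of ten, that is ten to the 2.48. Saturday's catalyst charge is ten to the −2.48 of its starting material charge, so the exponents nearly cancel.

4. That sum is our quantity: the turnover budget, meaning pace times time times catalyst over starting material. It is the fraction of the starting material charged that the catalyst would turn at the noon pace. For Saturday's it is 1.01, and for Monday's 0.161.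

5. Now the ledger. In Saturday's, the forms of catalyst hold at most 0.667 % of the charge, with a spent catalyst counted as two, so we strike that entry. The turned fraction is entered as target plus over-reaction product, a split the noon run does not show. On this estimate, Monday's books leave 0.839 as starting material.

6. We therefore commit to the flasks ranking by catalyst charge, with Monday's target estimated below 0.161. Saturday's budget of 1.01 is more than the whole charge, so we enter at most the charge, split between target and over-reaction product.

7. The forecast gives Saturday's > Sunday's > Tuesday's > Thursday's > Friday's > Monday's, with 23.5 % on top (range 16 % to 33 %) and 9.3 % at the bottom (range 6 % to 14 %). Its ground is this: “That points to catalyst death, not substrate depletion”. Here we differ: our books enter no loss of catalyst.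

The flasks stand in the order Saturday's > Sunday's > Tuesday's > Thursday's > Friday's > Monday's.

    catalyst intermediate A → free catalyst + target (k = 17.0 /min)
    catalyst intermediate B → free catalyst + second product (k = 3.80 /min)
    target → over-reaction product (k = 0.00830 /min)
    second substrate + free catalyst ⇌ catalyst intermediate B (K = 0.240 /M, k = 160 /M/min)
    2 second substrate → self-condensation product (k = 0.00480 /M/min)
    catalyst intermediate A + target → spent catalyst (k = 0.00220 /M/min)
    starting material + free catalyst ⇌ catalyst intermediate A (K = 0.340 /M, k = 7.90 /M/min)

Saturday's holds 41.7 % of target at 2.50 h, above the forecast's range, and its spent catalyst is 1.51 % of the catalyst charged. Against its budget of 1.01, Saturday's has 15 % of its starting material left unbound, and over-reaction product holds 43.7 %. Monday's holds 13.7 % of target, and its budget of 0.161 stands below its conversion of 24.2 %.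

The runs are calculated on assumed constants; scatter was added.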